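**Plan**
- Retrosynthesis: first cut the C2–C3 bond of ring C (back to an α-diazo ketone of an aryl benzyl ether), then the O1–CH2 ether bond (ring A phenol + ring B benzylic alcohol), then the aryl–allyl bond of ring B (aryl iodide + allylic bromide from geranyl acetate).
- Forward: the hydrated geranyl chain is made from geranyl acetate and joined to ring B by copper-catalysed allylation; ring B is joined to ring A by Mitsunobu etherification; diazo transfer follows; ring C closes last and the silyl groups then come off.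
- Enabling feature: the O1–CH2–Ar methylene (future C2) carries two enantiotopic, hydridic C–H bonds (α to the ring C ether oxygen and benzylic to the para-oxygenated ring B), five atoms away from the ketone α-carbon (future C3).
- Stereochemistry: (2S) is set by catalyst control in the carbene C–H insertion (chiral dirhodium tetracarboxylate); the E-olefin is carried over unchanged from geranyl acetate.

Key step: step 12

The enantiomer of Rh2(PTTL)4 that delivers the (2S) product is used, the sense being checked in a model run. TBS = tert-butyldimethylsilyl, TES = triethylsilyl.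

**Step 1**
Reactants: 1 geranyl acetate
Product: 3 (E)-7-hydroxy-3,7-dimethyloct-2-en-1-yl acetate, via organomercury acetate 2 (not isolated)
Conditions: Hg(OAc)2, THF/H2O, 0 °C → rt; then NaBH4, 3 M aq NaOH, 0 °C, short contact
Reagents that add atoms: water, O
Why: Markovnikov oxymercuration–demercuration should hydrate only the electron-rich remote 6,7-olefin, because the 2,3-olefin is deactivated by the allylic acetate, so the E-olefin stays untouched.

**Step 2**
Reactants: 3 (E)-7-hydroxy-3,7-dimethyloct-2-en-1-yl acetate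
Product: 4 (E)-3,7-dimethyl-7-(triethylsilyloxy)oct-2-en-1-yl acetate
Conditions: TESOTf, 2,6-lutidine, CH2Cl2, −78 → 0 °C
Reagents that add atoms: triethylsilyl trifluoromethanesulfonate, CC[Si](CC)(CC)OS(=O)(=O)C(F)(F)F
Why: Silyl triflate silylation is the standard way to cap a hindered tertiary alcohol, which must be masked before the Grignard, enolate and carbene steps.

**Step 3**
Reactants: 4 (E)-3,7-dimethyl-7-(triethylsilyloxy)oct-2-en-1-yl acetate
Product: 5 (E)-3,7-dimethyl-7-(triethylsilyloxy)oct-2-en-1-ol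
Conditions: K2CO3 (cat.), MeOH, 0 °C → rt
Reagents that add atoms: none
Why: Base-catalysed transesterification removes the primary acetate, and the hindered tertiary TES ether should survive catalytic carbonate in methanol.

**Step 4**
Reactants: 5 (E)-3,7-dimethyl-7-(triethylsilyloxy)oct-2-en-1-ol
Product: 6 (E)-1-bromo-3,7-dimethyl-7-(triethylsilyloxy)oct-2-ene
Conditions: CBr4, PPh3, CH2Cl2, 0 °C
Reagents that add atoms: carbon tetrabromide, BrC(Br)(Br)Br
Why: The Appel reaction converts primary allylic alcohols of the geraniol type into the bromides under neutral conditions, without allylic transposition or loss of E geometry.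

**Step 5**
Reactants: 7 methyl 4-hydroxy-3-iodobenzoate
Product: 8 methyl 4-(tert-butyldimethylsilyloxy)-3-iodobenzoate
Conditions: TBSCl, imidazole, DMF, rt
Reagents that add atoms: tert-butyldimethylsilyl chloride, CC(C)(C)[Si](C)(C)Cl
Why: Routine phenol silylation gives a protecting group that tolerates the organometallic, hydride, Mitsunobu and carbene steps and leaves with fluoride at the end.

**Step 6**
Reactants: 8 methyl 4-(tert-butyldimethylsilyloxy)-3-iodobenzoate; 6 (E)-1-bromo-3,7-dimethyl-7-(triethylsilyloxy)oct-2-ene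
Product: 10 methyl 4-(tert-butyldimethylsilyloxy)-3-[(E)-3,7-dimethyl-7-(triethylsilyloxy)oct-2-en-1-yl]benzoate, via arylmagnesium chloride 9 (not isolated)
Conditions: 8 (1.2 equiv), i-PrMgCl·LiCl, THF, −40 °C; then CuBr·SMe2 (10 mol%), 6, −40 → 0 °C
Reagents that add atoms: none
Why: Iodine–magnesium exchange at low temperature tolerates the ester, and copper-catalysed allylic substitution should occur at the unhindered α-carbon of the primary bromide (the γ-carbon is fully substituted) with retention of the E-olefin.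

**Step 7**
Reactants: 10 methyl 4-(tert-butyldimethylsilyloxy)-3-[(E)-3,7-dimethyl-7-(triethylsilyloxy)oct-2-en-1-yl]benzoate
Product: 11 {4-(tert-butyldimethylsilyloxy)-3-[(E)-3,7-dimethyl-7-(triethylsilyloxy)oct-2-en-1-yl]phenyl}methanol
Conditions: DIBAL-H (2.5 equiv), CH2Cl2, −78 → 0 °C; Rochelle salt work-up
Reagents that add atoms: none
Why: DIBAL-H reduction of the aryl ester to the benzylic alcohol leaves silyl ethers and the trisubstituted olefin untouched.

**Step 8**
Reactants: 12 2,4,6-trihydroxyacetophenone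
Product: 13 1-[2,4-bis(tert-butyldimethylsilyloxy)-6-hydroxyphenyl]ethan-1-one
Conditions: TBSCl (2.1 equiv), imidazole, CH2Cl2/DMF, 0 °C → rt
Reagents that add atoms: tert-butyldimethylsilyl chloride, CC(C)(C)[Si](C)(C)Cl
Why: The para hydroxyl and one ortho hydroxyl are silylated, after which the remaining ortho hydroxyl is locked in a strong hydrogen bond to the carbonyl and should stay free.

**Step 9**
Reactants: 13 1-[2,4-bis(tert-butyldimethylsilyloxy)-6-hydroxyphenyl]ethan-1-one; 11 {4-(tert-butyldimethylsilyloxy)-3-[(E)-3,7-dimethyl-7-(triethylsilyloxy)oct-2-en-1-yl]phenyl}methanol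
Product: 14 1-[2,4-bis(tert-butyldimethylsilyloxy)-6-({4-(tert-butyldimethylsilyloxy)-3-[(E)-3,7-dimethyl-7-(triethylsilyloxy)oct-2-en-1-yl]phenyl}methoxy)phenyl]ethan-1-one
Conditions: PPh3, DIAD, THF, 0 °C → rt
Reagents that add atoms: none
Why: Mitsunobu etherification alkylates the acidic, chelated phenol at oxygen with the primary benzylic alcohol under neutral conditions that spare the aryl silyl ethers.

**Step 10**
Reactants: 14 the aryl benzyl ether methyl ketone
Product: 15 1-[2,4-bis(tert-butyldimethylsilyloxy)-6-({4-(tert-butyldimethylsilyloxy)-3-[(E)-3,7-dimethyl-7-(triethylsilyloxy)oct-2-en-1-yl]phenyl}methoxy)phenyl]-4,4,4-trifluorobutane-1,3-dione (used crude)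
Conditions: LiHMDS, THF, −78 °C; CF3CO2CH2CF3, −78 °C; then AcOH
Reagents that add atoms: 2,2,2-trifluoroethyl trifluoroacetate, O=C(OCC(F)(F)F)C(F)(F)F
Why: Claisen condensation of the kinetic lithium enolate of the only enolisable position (the acetyl methyl) with the activated trifluoroacetate ester prepares the methyl group for diazo transfer.

**Step 11**
Reactants: 15 the trifluoromethyl 1,3-diketone
Product: 16 1-[2,4-bis(tert-butyldimethylsilyloxy)-6-({4-(tert-butyldimethylsilyloxy)-3-[(E)-3,7-dimethyl-7-(triethylsilyloxy)oct-2-en-1-yl]phenyl}methoxy)phenyl]-2-diazoethan-1-one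
Conditions: MsN3, Et3N, H2O (1 equiv), MeCN, rt
Reagents that add atoms: methanesulfonyl azide, CS(=O)(=O)N=[N+]=[N-]
Why: Deacylative Regitz diazo transfer to the activated methylene, with loss of the trifluoroacetyl group as the N-acyl sulfonamide, gives the terminal α-diazo ketone under mild conditions that silyl ethers tolerate.

**Step 12**
Reactants: 16 the α-diazo ketone
Product: 17 (2S)-5,7-bis(tert-butyldimethylsilyloxy)-2-{4-(tert-butyldimethylsilyloxy)-3-[(E)-3,7-dimethyl-7-(triethylsilyloxy)oct-2-en-1-yl]phenyl}chroman-4-one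
Conditions: Rh2(PTTL)4 (dirhodium tetrakis[N-phthaloyl-tert-leucinate], 1 mol%; ligand antipode chosen for the (2S) product), CH2Cl2, 4 Å MS, −20 °C, slow addition of 16 (final 0.01 M)
Reagents that add atoms: none
Why: Loss of N2 at the dirhodium centre gives an electrophilic rhodium carbene whose carbon (future C3) inserts, through a concerted but asynchronous three-centre transition state with hydride-transfer character, into one C–H bond of the O–CH2–Ar methylene (future C2), forming the C2–C3 bond and releasing the catalyst. The closest known reaction type is the intramolecular C–H insertion of 2-alkoxyaryl diazoketones to chroman-4-ones under chiral dirhodium carboxylate catalysis, together with carbene insertion into aryl benzyl ether C–H bonds. Ring C closes as a 1,6-C–H insertion through a six-membered chair-like transition state; the usual 1,5-position is the ether oxygen and carries no hydrogen. The C2 stereocentre is set under catalyst control, the chiral carboxylate ligand wall distinguishing the two enantiotopic benzylic hydrogens. The step needs chemoselectivity for C–H insertion over oxonium ylide formation with 1,2-benzyl shift, over attack on the ortho silyl ether and over cyclopropanation of the side-chain olefin. This should be secured because the ether oxygen is a weak donor (its lone pair is conjugated with the acyl-bearing ring A), the C–H bond is doubly activated (α-oxygen, benzylic to the electron-rich ring B), the ortho OTBS group has no α-C–H, and slow addition at high dilution suppresses bimolecular paths.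

**Step 13**
Reactants: 17 the tetrasilylated (2S)-flavanone
Product: 18 (2S)-5,7-dihydroxy-2-{4-hydroxy-3-[(E)-7-hydroxy-3,7-dimethyloct-2-en-1-yl]phenyl}-2,3-dihydro-4H-chromen-4-one
Conditions: HF·pyridine, pyridine, THF, 0 °C → rt
Reagents that add atoms: none
Why: Buffered, non-basic fluoride desilylation should cleave the three aryl TBS ethers and the tertiary TES ether without forming free phenoxide (which would open ring C to the chalcone and racemise C2) and without acid strong enough to add the phenol to the olefin.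

**Compound list**
1 | geranyl acetate | CC(=O)OC/C=C(\C)CCC=C(C)C | starting material
2 | (E)-6-(acetoxymercurio)-7-hydroxy-3,7-dimethyloct-2-en-1-yl acetate (racemic at C6) | CC(=O)OC/C=C(\C)CCC([Hg]OC(C)=O)C(C)(C)O | intermediate
3 | (E)-7-hydroxy-3,7-dimethyloct-2-en-1-yl acetate | CC(=O)OC/C=C(\C)CCCC(C)(C)O | intermediate
4 | (E)-3,7-dimethyl-7-(triethylsilyloxy)oct-2-en-1-yl acetate | CC(=O)OC/C=C(\C)CCCC(C)(C)O[Si](CC)(CC)CC | intermediate
5 | (E)-3,7-dimethyl-7-(triethylsilyloxy)oct-2-en-1-ol | OC/C=C(\C)CCCC(C)(C)O[Si](CC)(CC)CC | intermediate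
6 | (E)-1-bromo-3,7-dimethyl-7-(triethylsilyloxy)oct-2-ene | BrC/C=C(\C)CCCC(C)(C)O[Si](CC)(CC)CC | intermediate
7 | methyl 4-hydroxy-3-iodobenzoate | COC(=O)c1ccc(O)c(I)c1 | starting material
8 | methyl 4-(tert-butyldimethylsilyloxy)-3-iodobenzoate | COC(=O)c1ccc(O[Si](C)(C)C(C)(C)C)c(I)c1 | intermediate
9 | [2-(tert-butyldimethylsilyloxy)-5-(methoxycarbonyl)phenyl]magnesium chloride (LiCl complex) | COC(=O)c1ccc(O[Si](C)(C)C(C)(C)C)c([Mg]Cl)c1 | intermediate
10 | methyl 4-(tert-butyldimethylsilyloxy)-3-[(E)-3,7-dimethyl-7-(triethylsilyloxy)oct-2-en-1-yl]benzoate | COC(=O)c1ccc(O[Si](C)(C)C(C)(C)C)c(C/C=C(\C)CCCC(C)(C)O[Si](CC)(CC)CC)c1 | intermediate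
11 | {4-(tert-butyldimethylsilyloxy)-3-[(E)-3,7-dimethyl-7-(triethylsilyloxy)oct-2-en-1-yl]phenyl}methanol | OCc1ccc(O[Si](C)(C)C(C)(C)C)c(C/C=C(\C)CCCC(C)(C)O[Si](CC)(CC)CC)c1 | intermediate
12 | 2,4,6-trihydroxyacetophenone | CC(=O)c1c(O)cc(O)cc1O | starting material
13 | 1-[2,4-bis(tert-butyldimethylsilyloxy)-6-hydroxyphenyl]ethan-1-one | CC(=O)c1c(O)cc(O[Si](C)(C)C(C)(C)C)cc1O[Si](C)(C)C(C)(C)C | intermediate
14 | 1-[2,4-bis(tert-butyldimethylsilyloxy)-6-({4-(tert-butyldimethylsilyloxy)-3-[(E)-3,7-dimethyl-7-(triethylsilyloxy)oct-2-en-1-yl]phenyl}methoxy)phenyl]ethan-1-one | CC(=O)c1c(OCc2ccc(O[Si](C)(C)C(C)(C)C)c(C/C=C(\C)CCCC(C)(C)O[Si](CC)(CC)CC)c2)cc(O[Si](C)(C)C(C)(C)C)cc1O[Si](C)(C)C(C)(C)C | intermediate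
15 | 4,4,4-trifluorobutane-1,3-dione derived from 14 (acetyl CH3 replaced by CH2C(=O)CF3) | O=C(CC(=O)C(F)(F)F)c1c(OCc2ccc(O[Si](C)(C)C(C)(C)C)c(C/C=C(\C)CCCC(C)(C)O[Si](CC)(CC)CC)c2)cc(O[Si](C)(C)C(C)(C)C)cc1O[Si](C)(C)C(C)(C)C | intermediate
16 | 2-diazoethan-1-one derived from 14 (acetyl CH3 replaced by CH=N2) | [N-]=[N+]=CC(=O)c1c(OCc2ccc(O[Si](C)(C)C(C)(C)C)c(C/C=C(\C)CCCC(C)(C)O[Si](CC)(CC)CC)c2)cc(O[Si](C)(C)C(C)(C)C)cc1O[Si](C)(C)C(C)(C)C | intermediate
17 | (2S)-5,7-bis(tert-butyldimethylsilyloxy)-2-{4-(tert-butyldimethylsilyloxy)-3-[(E)-3,7-dimethyl-7-(triethylsilyloxy)oct-2-en-1-yl]phenyl}chroman-4-one | C/C(=C\Cc1cc([C@@H]2CC(=O)c3c(O[Si](C)(C)C(C)(C)C)cc(O[Si](C)(C)C(C)(C)C)cc3O2)ccc1O[Si](C)(C)C(C)(C)C)CCCC(C)(C)O[Si](CC)(CC)CC | intermediate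
18 | (2S)-5,7-dihydroxy-2-{4-hydroxy-3-[(E)-7-hydroxy-3,7-dimethyloct-2-en-1-yl]phenyl}-2,3-dihydro-4H-chromen-4-one | C/C(=C\Cc1cc([C@@H]2CC(=O)c3c(O)cc(O)cc3O2)ccc1O)CCCC(C)(C)O | target

**Totals**
Total step count: 13. Longest linear sequence: 11 steps (steps 1–4, 6, 7, 9–13).

**Steps most likely to fail**

1. Step 12 (carbene C–H insertion). The catalyst may discriminate poorly between the two enantiotopic benzylic hydrogens, or the carbene may be captured by the ether oxygen and undergo a 1,2-benzyl shift instead of inserting. The fallback sets out from 11 and 13 and comes back at 17. Alcohol 11 is oxidised with MnO2 (CH2Cl2, rt) to 4-(tert-butyldimethylsilyloxy)-3-[(E)-3,7-dimethyl-7-(triethylsilyloxy)oct-2-en-1-yl]benzaldehyde F1. F1 and ketone 13 are condensed with pyrrolidine (toluene, 40 °C) through the 2'-hydroxychalcone F2, which closes in the same flask by oxa-Michael addition to the racemic flavanone F3. F3 is then resolved by asymmetric transfer hydrogenation (Cp*RhCl[(R,R)-TsDPEN], HCO2H/Et3N, EtOAc, stopped near half conversion, the ligand antipode being chosen so that the (2R)-ketone reacts fast). This should reduce the unwanted enantiomer to the cis-(2R,4R)-flavan-4-ol F4 and leave the (2S)-ketone 17 for chromatographic separation.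

2. Step 6 (aryl–allyl coupling). The nucleophile may attack the γ-carbon of the allylic bromide to give the branched isomer, the silyl group may migrate from oxygen to the metalated carbon, or the Grignard reagent may add to the ester. The fallback sets out from 8 and comes back at 10. Iodide 8 is converted by Miyaura borylation (B2pin2, Pd(dppf)Cl2, KOAc, dioxane, 80 °C) into methyl 4-(tert-butyldimethylsilyloxy)-3-(4,4,5,5-tetramethyl-1,3,2-dioxaborolan-2-yl)benzoate F5. F5 is coupled with bromide 6 in a Suzuki–Miyaura allyl–aryl coupling (Pd(PPh3)4, anhydrous K3PO4, toluene, 60 °C). The π-allylpalladium intermediate should be arylated at its unsubstituted terminus to give 10.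

3. Step 9 (Mitsunobu etherification). The activated p-silyloxybenzylic oxyphosphonium may ionise and C-benzylate the electron-rich ring A, or the hydrogen-bonded phenol may react sluggishly. The fallback sets out from 11 and comes back at 14. Alcohol 11 is converted under Appel conditions (CBr4, PPh3, CH2Cl2, 0 °C) into the benzylic bromide {4-(bromomethyl)-2-[(E)-3,7-dimethyl-7-(triethylsilyloxy)oct-2-en-1-yl]phenoxy}(tert-butyl)dimethylsilane F6. F6 then alkylates phenol 13 at oxygen in a Williamson etherification (K2CO3, acetone, rt) to give 14.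

**Further compounds**
F1 | step 12 | 4-(tert-butyldimethylsilyloxy)-3-[(E)-3,7-dimethyl-7-(triethylsilyloxy)oct-2-en-1-yl]benzaldehyde | O=Cc1ccc(O[Si](C)(C)C(C)(C)C)c(C/C=C(\C)CCCC(C)(C)O[Si](CC)(CC)CC)c1
F2 | step 12 | (E)-1-[2,4-bis(tert-butyldimethylsilyloxy)-6-hydroxyphenyl]-3-{4-(tert-butyldimethylsilyloxy)-3-[(E)-3,7-dimethyl-7-(triethylsilyloxy)oct-2-en-1-yl]phenyl}prop-2-en-1-one | O=C(/C=C/c1ccc(O[Si](C)(C)C(C)(C)C)c(C/C=C(\C)CCCC(C)(C)O[Si](CC)(CC)CC)c1)c1c(O)cc(O[Si](C)(C)C(C)(C)C)cc1O[Si](C)(C)C(C)(C)C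
F3 | step 12 | racemic 5,7-bis(tert-butyldimethylsilyloxy)-2-{4-(tert-butyldimethylsilyloxy)-3-[(E)-3,7-dimethyl-7-(triethylsilyloxy)oct-2-en-1-yl]phenyl}chroman-4-one | C/C(=C\Cc1cc(C2CC(=O)c3c(O[Si](C)(C)C(C)(C)C)cc(O[Si](C)(C)C(C)(C)C)cc3O2)ccc1O[Si](C)(C)C(C)(C)C)CCCC(C)(C)O[Si](CC)(CC)CC
F4 | step 12 | (2R,4R)-5,7-bis(tert-butyldimethylsilyloxy)-2-{4-(tert-butyldimethylsilyloxy)-3-[(E)-3,7-dimethyl-7-(triethylsilyloxy)oct-2-en-1-yl]phenyl}chroman-4-ol | C/C(=C\Cc1cc([C@H]2C[C@@H](O)c3c(O[Si](C)(C)C(C)(C)C)cc(O[Si](C)(C)C(C)(C)C)cc3O2)ccc1O[Si](C)(C)C(C)(C)C)CCCC(C)(C)O[Si](CC)(CC)CC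
F5 | step 6 | methyl 4-(tert-butyldimethylsilyloxy)-3-(4,4,5,5-tetramethyl-1,3,2-dioxaborolan-2-yl)benzoate | COC(=O)c1ccc(O[Si](C)(C)C(C)(C)C)c(B2OC(C)(C)C(C)(C)O2)c1
F6 | step 9 | {4-(bromomethyl)-2-[(E)-3,7-dimethyl-7-(triethylsilyloxy)oct-2-en-1-yl]phenoxy}(tert-butyl)dimethylsilane | BrCc1ccc(O[Si](C)(C)C(C)(C)C)c(C/C=C(\C)CCCC(C)(C)O[Si](CC)(CC)CC)c1
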